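**Strategy.** Ring C (the dihydropyran) is disconnected across O1–C2 and C3–C4. The feature exploited is that O1–C8a–C4a–C4 is a latent o-quinone methide of phloroglucinol ring A, while C2–C3 with ring B is a β-aryl enol ether. One magnesium-triggered cascade (carbonate migration, elimination, inverse-demand oxa-Diels–Alder) unites the two fully substituted aromatic halves, closes the only ring that has to be made and sets C3 through a 2-phenylcyclohexyl auxiliary on the enol oxygen. The precursors are an o-(Boc-oxy)benzyl alcohol that already carries 5-OMe, 6-prenyl and 7-OBoc, and an (E)-styryl ether. Ionic reduction then excises the auxiliary at C2; fluoride frees both phenols.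

Key step: step 8

Numbering: isoflavan numbering (O1, C2, C3, C4, C4a, C5–C8, C8a; ring B primed) is used; the target is (3R).
Assumption: the facial sense in step 8 is assigned from the s-trans, phenyl-shielded rotamer model of 2-phenylcyclohexyl enol ethers. If the other face reacts, the equally available (1S,2R)-alcohol is carried through the same steps.

Step 1
Reactants: 1 2,4,6-trihydroxybenzaldehyde; 2 prenyl bromide (1-bromo-3-methylbut-2-ene)
Product: 3 2,4,6-trihydroxy-3-(3-methylbut-2-enyl)benzaldehyde
Conditions: KOH (1 equiv), MeOH–H2O, 0 °C to rt, 2 (0.9 equiv) added slowly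
Reagents that add atoms: none
Why: Phenolate C-alkylation (SN2) of a phloroglucinol-type ambident anion, in which the protic medium masks the oxygens by hydrogen bonding so that carbon reacts, the two free ring positions are equivalent, and a deficit of bromide holds back double prenylation.

Step 2
Reactants: 3 2,4,6-trihydroxy-3-(3-methylbut-2-enyl)benzaldehyde
Product: 4 4,6-bis(tert-butoxycarbonyloxy)-2-hydroxy-3-(3-methylbut-2-enyl)benzaldehyde
Conditions: Boc2O (2.05 equiv), DMAP (5 mol%), i-Pr2NEt (0.2 equiv), THF, 0 °C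
Reagents that add atoms: di-tert-butyl dicarbonate CC(C)(C)OC(=O)OC(=O)OC(C)(C)C
Why: DMAP-catalysed O-acylation (carbonate formation), in which the non-chelated 4-OH and the unhindered 6-OH react while the 2-OH, wedged between prenyl and formyl and locked in the hydrogen bond to C=O, should stay free.

Step 3
Reactants: 4 4,6-bis(tert-butoxycarbonyloxy)-2-hydroxy-3-(3-methylbut-2-enyl)benzaldehyde
Product: 5 4,6-bis(tert-butoxycarbonyloxy)-2-methoxy-3-(3-methylbut-2-enyl)benzaldehyde
Conditions: MeOH (1.5 equiv), PPh3, DIAD, THF, 0 °C to rt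
Reagents that add atoms: methanol CO
Why: Mitsunobu etherification, whose neutral redox conditions methylate the hindered chelated phenol at a small methyl-oxyphosphonium centre without the free base that would cleave or scramble the aryl carbonates.

Step 4
Reactants: 5 4,6-bis(tert-butoxycarbonyloxy)-2-methoxy-3-(3-methylbut-2-enyl)benzaldehyde
Product: 6 [4,6-bis(tert-butoxycarbonyloxy)-2-methoxy-3-(3-methylbut-2-enyl)phenyl]methanol
Conditions: DIBAL-H (1.05 equiv), CH2Cl2, −78 °C; AcOH quench at −78 °C, then aq. Rochelle salt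
Reagents that add atoms: none
Why: 1,2-Hydride reduction, in which the aldehyde far outruns the hindered carbonates and the trisubstituted alkene at −78 °C, and the weakly nucleophilic aluminium alkoxide should not start carbonate migration before the cold acidic quench.

Step 5
Reactants: 7 4-hydroxy-2-methoxybenzaldehyde
Product: 8 2-methoxy-4-(triisopropylsilyloxy)benzaldehyde
Conditions: TIPSCl, imidazole, DMF, rt
Reagents that add atoms: chlorotriisopropylsilane CC(C)[Si](Cl)(C(C)C)C(C)C
Why: Standard phenol silylation; TIPS is chosen because it should outlast carbonate base at 80 °C, the Grignard base and cold BF3 and then leave with fluoride.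

Step 6
Reactants: 8 2-methoxy-4-(triisopropylsilyloxy)benzaldehyde
Product: 9 (E)-1-(2-iodovinyl)-2-methoxy-4-(triisopropylsilyloxy)benzene
Conditions: CHI3 (2 equiv), CrCl2 (6 equiv), THF, 0 °C
Reagents that add atoms: iodoform IC(I)I
Why: Takai olefination, in which the gem-dichromium reagent from iodoform adds to the aromatic aldehyde and eliminates to the (E)-vinyl iodide, fixing the alkene geometry on which the later stereochemical outcome depends.

Step 7
Reactants: 9 (E)-1-(2-iodovinyl)-2-methoxy-4-(triisopropylsilyloxy)benzene; 10 (1R,2S)-trans-2-phenylcyclohexanol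
Product: 11 (E)-2-methoxy-1-{2-[(1R,2S)-2-phenylcyclohexyloxy]vinyl}-4-(triisopropylsilyloxy)benzene
Conditions: CuI (10 mol%), 3,4,7,8-tetramethyl-1,10-phenanthroline (20 mol%), Cs2CO3 (1.5 equiv), toluene, 80 °C
Reagents that add atoms: none
Why: Copper-catalysed Ullmann-type C(sp2)–O coupling of a vinyl iodide with a secondary alcohol, which retains the alkene geometry and leaves the carbinol centre untouched, while the (E)-iodide lacks the anti H/I arrangement needed for easy elimination to the alkyne.

Step 8
Reactants: 6 [4,6-bis(tert-butoxycarbonyloxy)-2-methoxy-3-(3-methylbut-2-enyl)phenyl]methanol; 11 (E)-2-methoxy-1-{2-[(1R,2S)-2-phenylcyclohexyloxy]vinyl}-4-(triisopropylsilyloxy)benzene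
Product: 14 tert-butyl (2S,3R)-5-methoxy-3-[2-methoxy-4-(triisopropylsilyloxy)phenyl]-6-(3-methylbut-2-enyl)-2-[(1R,2S)-2-phenylcyclohexyloxy]chroman-7-yl carbonate, via benzylic carbonate 12 (not isolated), via o-quinone methide 13 (not isolated)
Conditions: t-BuMgCl (1.0 equiv), 11 (1.5–2 equiv, excess recovered), Et2O, −78 °C to rt; aq. NH4Cl
Reagents that add atoms: none
Why: t-BuMgCl deprotonates the benzylic alcohol, the alkoxide takes over the neighbouring C8a-O-Boc group through a six-membered transition state (12), and the magnesium phenoxide expels tert-butyl carbonate to give 13, which 11 traps as it forms in a concerted, asynchronous inverse-electron-demand oxa-[4+2] cycloaddition. The closest known reaction type is the low-temperature anionic generation of o-quinone methides from o-(Boc-oxy)benzyl alcohols with cycloaddition to enol ethers, which includes 2-phenylcyclohexyl vinyl ethers as chiral 2π partners and β-aryl enol ethers as isoflavan precursors. Ring C is closed intermolecularly in the [4+2] mode (O1–C8a–C4a–C4 plus C2=C3), so C3–C4 and O1–C2 form in one operation. Suprafacial addition to the (E)-alkene gives the 2,3-trans acetal, and in the s-trans rotamer, with the carbinol C–H eclipsing the vinyl plane, the auxiliary phenyl covers one face so that the heterodiene adds to the other and gives (2S,3R); endo versus exo approach is irrelevant because C4 is a CH2 group. Regiochemistry follows from the enol ether HOMO, whose largest coefficient lies on the aryl-bearing carbon β to oxygen and meets the electrophilic methide carbon C4. Only the Boc group ortho to the CH2O can migrate (the para C7-OBoc stays), the prenyl alkene is far less nucleophilic than the enol ether, and excess 11 competes with self-condensation of 13.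

Step 9
Reactants: 14 tert-butyl (2S,3R)-5-methoxy-3-[2-methoxy-4-(triisopropylsilyloxy)phenyl]-6-(3-methylbut-2-enyl)-2-[(1R,2S)-2-phenylcyclohexyloxy]chroman-7-yl carbonate
Product: 15 tert-butyl (3R)-5-methoxy-3-[2-methoxy-4-(triisopropylsilyloxy)phenyl]-6-(3-methylbut-2-enyl)chroman-7-yl carbonate
Conditions: Et3SiH (5 equiv), BF3·OEt2 (1.5 equiv), CH2Cl2, 4 Å MS, −78 to −40 °C; cold aq. NaHCO3
Reagents that add atoms: none
Why: Ionic (Kursanov–Parnes-type) acetal reduction, in which BF3 binds the more basic exocyclic alkyl oxygen, the auxiliary leaves, and excess silane should reduce the cyclic oxocarbenium ion faster than it can lose H-3, so C3 is untouched and the low temperature spares Boc, TIPS and prenyl.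

Step 10
Reactants: 15 tert-butyl (3R)-5-methoxy-3-[2-methoxy-4-(triisopropylsilyloxy)phenyl]-6-(3-methylbut-2-enyl)chroman-7-yl carbonate
Product: 16 (3R)-3-(4-hydroxy-2-methoxyphenyl)-5-methoxy-6-(3-methylbut-2-enyl)chroman-7-ol (target)
Conditions: TBAF·3H2O (4 equiv), THF, Ar, 0 °C to rt; aq. NH4Cl
Reagents that add atoms: none
Why: Fluoride desilylation combined with hydrolysis of the base-labile aryl tert-butyl carbonate in the basic wet fluoride medium; no acid is present, so the 7-OH/prenyl pair should not cyclise, and C3 carries no acidic hydrogen.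

**Compound list**
1 | 2,4,6-trihydroxybenzaldehyde | O=Cc1c(O)cc(O)cc1O | starting material
2 | prenyl bromide | CC(C)=CCBr | starting material
3 | 2,4,6-trihydroxy-3-(3-methylbut-2-enyl)benzaldehyde | O=Cc1c(O)cc(O)c(CC=C(C)C)c1O | intermediate
4 | 4,6-bis(tert-butoxycarbonyloxy)-2-hydroxy-3-(3-methylbut-2-enyl)benzaldehyde | O=Cc1c(OC(=O)OC(C)(C)C)cc(OC(=O)OC(C)(C)C)c(CC=C(C)C)c1O | intermediate
5 | 4,6-bis(tert-butoxycarbonyloxy)-2-methoxy-3-(3-methylbut-2-enyl)benzaldehyde | O=Cc1c(OC(=O)OC(C)(C)C)cc(OC(=O)OC(C)(C)C)c(CC=C(C)C)c1OC | intermediate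
6 | [4,6-bis(tert-butoxycarbonyloxy)-2-methoxy-3-(3-methylbut-2-enyl)phenyl]methanol | OCc1c(OC(=O)OC(C)(C)C)cc(OC(=O)OC(C)(C)C)c(CC=C(C)C)c1OC | intermediate
7 | 4-hydroxy-2-methoxybenzaldehyde | COc1cc(O)ccc1C=O | starting material
8 | 2-methoxy-4-(triisopropylsilyloxy)benzaldehyde | COc1cc(O[Si](C(C)C)(C(C)C)C(C)C)ccc1C=O | intermediate
9 | (E)-1-(2-iodovinyl)-2-methoxy-4-(triisopropylsilyloxy)benzene | COc1cc(O[Si](C(C)C)(C(C)C)C(C)C)ccc1/C=C/I | intermediate
10 | (1R,2S)-trans-2-phenylcyclohexanol | O[C@@H]1CCCC[C@H]1c1ccccc1 | starting material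
11 | (E)-β-aryl enol ether of 10 | COc1cc(O[Si](C(C)C)(C(C)C)C(C)C)ccc1/C=C/O[C@@H]1CCCC[C@H]1c1ccccc1 | intermediate
12 | benzylic tert-butyl carbonate with free C8a-OH (Boc-migrated isomer of 6, present as Mg phenoxide) | COc1c(COC(=O)OC(C)(C)C)c(O)cc(OC(=O)OC(C)(C)C)c1CC=C(C)C | intermediate
13 | 3-(tert-butoxycarbonyloxy)-5-methoxy-6-methylidene-4-(3-methylbut-2-enyl)cyclohexa-2,4-dien-1-one (o-quinone methide) | C=C1C(=O)C=C(OC(=O)OC(C)(C)C)C(CC=C(C)C)=C1OC | intermediate
14 | (2S,3R)-2-[(1R,2S)-2-phenylcyclohexyloxy]isoflavan acetal, 7-OBoc, 4'-OTIPS | COc1cc(O[Si](C(C)C)(C(C)C)C(C)C)ccc1[C@@H]1[C@@H](O[C@@H]3CCCC[C@H]3c3ccccc3)Oc2cc(OC(=O)OC(C)(C)C)c(CC=C(C)C)c(OC)c2C1 | intermediate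
15 | (3R)-isoflavan, 7-OBoc, 4'-OTIPS | COc1cc(O[Si](C(C)C)(C(C)C)C(C)C)ccc1[C@@H]1COc2cc(OC(=O)OC(C)(C)C)c(CC=C(C)C)c(OC)c2C1 | intermediate
16 | (3R)-3-(4-hydroxy-2-methoxyphenyl)-5-methoxy-6-(3-methylbut-2-enyl)chroman-7-ol | COc1cc(O)ccc1[C@@H]1COc2cc(O)c(CC=C(C)C)c(OC)c2C1 | target

Total steps: 10. Longest linear sequence: 7 (steps 1, 2, 3, 4, 8, 9, 10).

**Steps most likely to fail**

Step 8.
- **Risk:** cycloaddition of the hindered, 1,2-disubstituted enol ether may be slower than self-condensation of the quinone methide. Rotation about the O–vinyl bond may also erode facial selectivity.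
- **Fallback:** it sets out from 6 and 11 and returns at 15, moving the stereocontrol to a far more nucleophilic chiral enamine.
- Enol ether 11 is hydrolysed (aq. oxalic acid, THF, with 10 recovered) to arylacetaldehyde F1.
- F1 is condensed (4 Å MS, toluene) with (R)-2-[diphenyl(trimethylsilyloxy)methyl]pyrrolidine to (E)-enamine F2.
- With 13 released from 6 as in step 8, F2 should give aminal F3. The bulky pyrrolidine substituent shields one enamine face, as in aminocatalytic aldehyde/o-quinone methide annulations.
- A pH 5 buffer hydrolyses F3 to lactol F4, which Et3SiH/BF3·OEt2 at −78 °C reduces to 15.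

Step 9.
- **Risk:** ionisation may follow the endocyclic C2–O1 path (ring opening). The oxocarbenium ion may lose H-3, eroding enantiopurity. Acid may also strip the carbonate and attack the prenyl group.
- **Fallback:** it sets out from 14 and returns at 15, replacing cationic by radical deoxygenation.
- Mild hydrolysis (PPTS, aqueous acetone) gives lactol F4, and either mode of ionisation ends in this same lactol.
- 1,1'-Thiocarbonyldiimidazole/DMAP acylates the closed form to thiocarbonylimidazolide F5.
- Barton–McCombie reduction (Bu3SnH, AIBN, toluene, 80 °C) passes through the C2 radical, so no cation arises next to C3.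

Step 2.
- **Risk:** discrimination between the two chelated hydroxyls may be insufficient, or acylation may go too far, which would misplace OMe and O1 relative to prenyl.
- **Fallback:** it sets out from 1, returns at 5 and bypasses steps 1–3; regiochemistry is fixed by symmetry and a sigmatropic relay.
- Boc2O (1 equiv) goes to the only non-chelated hydroxyl and gives 4-carbonate F6.
- Mitsunobu methylation with one equivalent of MeOH differentiates the two equivalent chelated hydroxyls and gives monomethyl ether F7.
- A second Mitsunobu reaction with prenol gives aryl prenyl ether F8.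
- Eu(fod)3-catalysed tandem Claisen–Cope rearrangement (ortho shift, then [3,3] to the para position) gives phenol F9. There the prenyl can only sit between OMe and OBoc, and the hydroxyl destined to become O1 is free.
- Boc2O/DMAP then gives 5.

**Further compounds**
F1 | step 8 | 2-[2-methoxy-4-(triisopropylsilyloxy)phenyl]acetaldehyde | COc1cc(O[Si](C(C)C)(C(C)C)C(C)C)ccc1CC=O
F2 | step 8 | (E)-enamine of F1 with (R)-2-[diphenyl(trimethylsilyloxy)methyl]pyrrolidine | COc1cc(O[Si](C(C)C)(C(C)C)C(C)C)ccc1/C=C/N1CCC[C@@H]1C(O[Si](C)(C)C)(c1ccccc1)c1ccccc1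
F3 | step 8 | (2S,3R)-2-(pyrrolidin-1-yl)isoflavan aminal, 7-OBoc, 4'-OTIPS | COc1cc(O[Si](C(C)C)(C(C)C)C(C)C)ccc1[C@@H]1[C@@H](N3CCC[C@@H]3C(O[Si](C)(C)C)(c3ccccc3)c3ccccc3)Oc2cc(OC(=O)OC(C)(C)C)c(CC=C(C)C)c(OC)c2C1
F4 | step 8 | (3R)-2-hydroxyisoflavan lactol (anomers), 7-OBoc, 4'-OTIPS | COc1cc(O[Si](C(C)C)(C(C)C)C(C)C)ccc1[C@@H]1C(O)Oc2cc(OC(=O)OC(C)(C)C)c(CC=C(C)C)c(OC)c2C1
F5 | step 9 | (3R)-isoflavan-2-yl 1H-imidazole-1-carbothioate, 7-OBoc, 4'-OTIPS | COc1cc(O[Si](C(C)C)(C(C)C)C(C)C)ccc1[C@@H]1C(OC(=S)n3ccnc3)Oc2cc(OC(=O)OC(C)(C)C)c(CC=C(C)C)c(OC)c2C1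
F6 | step 2 | tert-butyl 4-formyl-3,5-dihydroxyphenyl carbonate | O=Cc1c(O)cc(OC(=O)OC(C)(C)C)cc1O
F7 | step 2 | tert-butyl 4-formyl-3-hydroxy-5-methoxyphenyl carbonate | O=Cc1c(O)cc(OC(=O)OC(C)(C)C)cc1OC
F8 | step 2 | tert-butyl 4-formyl-3-methoxy-5-(3-methylbut-2-enyloxy)phenyl carbonate | O=Cc1c(OCC=C(C)C)cc(OC(=O)OC(C)(C)C)cc1OC
F9 | step 2 | tert-butyl 4-formyl-5-hydroxy-3-methoxy-2-(3-methylbut-2-enyl)phenyl carbonate | O=Cc1c(O)cc(OC(=O)OC(C)(C)C)c(CC=C(C)C)c1OC
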